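## Structural features

The target is a 1,7-diarylheptanoid folded into one oxane (tetrahydropyran) ring. The ring is numbered O1, C2 (bearing a 2-(4-hydroxy-3-methoxyphenyl)ethyl chain), C3H2, C4 (secondary hydroxyl), C5H2 and C6 (bearing a 3,4-dihydroxy-5-methoxyphenyl ring). The stereocentres C2 (S), C4 (R) and C6 (S) are not adjacent: each is separated from the next by a methylene, and all three substituents are cis, that is equatorial on one chair. In open-chain terms (heptane C1 = ring C6, C3 = ring C4, C5 = ring C2) the ring oxygen belongs to C5, and the C3 and C5 oxygens are anti. The fragile parts are the catechol unit of the trioxygenated ring (air oxidation), the free guaiacol phenol, and the C6–O1 bond, which is benzylic to an electron-rich ring and therefore labile to acid and to hydrogenolysis. The real difficulty is the control of three remote carbinol centres, above all C6, which nothing directs in an open chain. The key step turns the lability of C6–O1 into an asset: the aryl ring on C6 carries an oxygen para to C6, so O1–C6 can be made and broken through a para-alkoxybenzyl (quinone-methide-like) cation, and C6 settles into the all-equatorial arrangement dictated by C2 and C4.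

## Logic of the disconnections

**20 from 19.** The three phenolic O–H bonds are traced back to O–CH2Ph bonds. Free phenols, the catechol above all, would not survive the enolate, hydride, Grignard and acid steps, whereas benzyl ethers pass through all of them and fall in one operation that adds only hydrogen. Nothing is gained in skeleton, but one late unmasking step is all that follows the key step. The demand is that hydrogenolysis spares the benzylic C6–O1 ring bond.

**19 from 18.** The ring bond O1–C6 is cut. It is the one ring bond that can be formed reversibly, so cutting it removes the ring and the C6 stereocentre together and leaves an acyclic triol in which the configuration at the benzylic carbon no longer matters. The demand is ionisation at that carbon only, capture by the C5 oxygen and not the C3 oxygen, and equilibration to the all-cis ring.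

**18 from 12 and 17 (17 from 16).** The bond between heptane C1 and the aryl ring is cut. This splits the molecule into an aryl nucleophile and a six-membered lactol that carries both fixed stereocentres and needs no protecting group. Because either C1 epimer serves, the addition needs no stereocontrol. The triol is formed under basic conditions, so the acid-labile benzylic carbinol meets acid for the first time in the key step. The demand is that the aryl metal adds to a masked aldehyde that carries two free hydroxyls, which costs extra reagent.

**16 from 15 from 13 (through 14).** Two O–benzyl bonds are cut, and then the C–O bond of the second phenol is traced back to a C–CHO bond. The bromine of 13 already sits para to the future central oxygen and the methoxy group is in place, so the aryl unit costs two steps. The demand is an ortho-hydroxy aldehyde for the aryl migration, which 13 has, and exclusion of air from 15.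

**12 from 11 from 9 (through 10).** The lactol C1–H bond goes back to the lactone carbonyl, and the lactone C1–O bond to an open tert-butyl ester. The lactone is an internally protected 3,5-dihydroxy acid whose half-reduction is far more dependable than that of an open ester, and two protection steps are saved. The demand is lactonisation without dehydration of the β-hydroxyl.

**9 from 8.** The C3–H bond is cut. The C3 carbinol is derived from a ketone by hydride delivery from the C5 hydroxyl, so the second stereocentre is relayed from the first. The demand is high anti selectivity.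

**8 from 5 and 6 (through 7).** The C2–C3 bond of the heptanoate is cut in a Claisen sense, which removes two carbons and returns a simple β-hydroxy ester. The demand is acylation of an acetate enolate by an ester that carries a free hydroxyl.

**5 from 4.** The C3–H bond of the pentanoate is cut. This is the only step that needs an external source of chirality, a catalyst. The demand is high enantioselectivity, because every later centre is relayed from this one.

**4 from 2 (through 3), 2 from 1.** The C2–C3 bond of the keto ester is cut (acylation of a malonate half-ester), and then the O–benzyl bond. This leads back to a commercial phenolic acid that already holds the aryl ring and three chain carbons. The demand is C-acylation without self-condensation.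

## Other disconnections considered

**Alternative 1:** The cut removes two carbon–carbon bonds at once, C3–C4 and C4–C5 of the ring numbering. C4 becomes the masked carbonyl carbon of the silyl dithiane A4, and the two halves become the (S)-alkyl oxirane A2 and the racemic aryl oxirane A3.
- **Forward step:** lithiated A4 would open A2 at its CH2 terminus, a polar co-solvent would trigger the 1,4-Brook shift of silicon from carbon to the new alkoxide, and the regenerated dithiane anion would open A3 to give A1. In A1 the silyloxy carbon is fixed, the benzylic carbinol is a mixture and no ring is closed.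
- **In its favour:** three fragments are joined in one flask, and A3 may be racemic because the benzylic centre would later be set by the same stereoconvergent ring closure as in the chosen plan.
- **Against it here:** A3 is an electron-rich styrene oxide and invites attack at the benzylic carbon or lithium-promoted rearrangement to an arylacetaldehyde. C4 arrives as a ketone equivalent with no stereocentre. After A1 there would remain desilylation, dithiane hydrolysis next to two oxidation-prone arenes, ring closure to the oxan-4-one A5, reduction of A5 to 19, and hydrogenolysis.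
- **Comparison:** on convergence the alternative is better. On control of C6 the two plans are equal, since both pass through the same benzylic cation. On structure the chosen plan enters its key step with two of three centres set where A1 has one. On step count the two should be about equal, because A2 and A3 need their own preparations and the tail after A1 is long.

**Alternative 2:** The cut is C5–C6 with the ring at the ketone level, leading to the enol acetal A6. A6 would come from 5 and the aldehyde A7 by saponification, acetalisation to the dioxanone A8 and carbonyl methylenation with Cp2TiMe2.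
- **Forward step:** Me2AlCl would bind the enol-ether oxygen of A6, the acetal C–O bond would break to give an aluminium enolate tethered to an aryl-stabilised oxocarbenium ion, and recombination at carbon would close A5 with the two substituents cis. Hydride reduction of A5 would give 19.
- **In its favour:** it is short and convergent, it uses the same chiral building block 5, and on step count it should beat the chosen plan by about two steps.
- **Against it here:** A8 and A6 are acid- and moisture-sensitive derivatives of an electron-rich benzaldehyde. The ion pair can fall apart to A7 and an enolate instead of recombining. The C4 carbinol is made last, by a ketone reduction whose selectivity rests only on axial attack.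
- **Comparison:** both plans close the ring at C6 through a cation stabilised by the same aryl ring. The alternative forms a C–C bond under kinetic chair control; the chosen plan forms a C–O bond under thermodynamic control. The chosen plan has C4 set before the key step and needs no redox adjustment afterwards. In robustness of intermediates the chosen plan is ahead; in brevity the alternative is.

**Alternative 3:** The cut is O1–C2 with unsaturation kept in the side chain. The precursor is A10, an anti-1,3-diol monosilyl ether with a stereodefined benzylic C6 carbinol and an (E)-arylallylic alcohol terminus.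
- **Forward step:** FeCl3·6H2O (trivalent iron) would ionise the arylallylic alcohol of either configuration to a 1-arylallyl cation, and the C6 hydroxyl would attack the terminus remote from the aryl ring. This would form O1–C2 and leave an (E)-styryl group on C2 of the all-cis oxane A9.
- **In its favour:** the cation is both allylic and conjugated to a guaiacyl ring whose para oxygen has only one ortho neighbour, so ionisation should be easier than in the chosen plan. On this mechanistic point the alternative is better. The catalyst is cheap.
- **Against it here:** the benzylic carbinol is now the nucleophile, so C6 must be made enantio- and diastereoselectively beforehand (anti to C4), and it is itself ionisable by the Lewis acid. A silyl group must be put on and taken off. The final hydrogenation of A9 must saturate a styrene beside an allylic C2–O bond, which invites hydrogenolysis of that bond.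
- **Comparison:** each plan uses stereoconvergence to waive control of one carbinol centre (C2 there, C6 here), and in concept they are equal. The chosen plan waives the centre that is hardest to make asymmetrically and keeps two aliphatic centres that a β-hydroxy ester relays. After A9 two operations remain, against one after 19. The overall step count should be about equal or slightly longer.

Key step: step 11

Assumption: the 4-benzyloxy group of the 3,4,5-trioxygenated ring, although flanked by two ortho substituents, still stabilises the benzylic cation enough for ionisation by catalytic p-TsOH near room temperature.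

## Route

Step 1
Reactants: 1 3-(4-hydroxy-3-methoxyphenyl)propanoic acid (dihydroferulic acid)
Product: 2 3-[4-(benzyloxy)-3-methoxyphenyl]propanoic acid
Conditions: BnBr (1.3 equiv), NaOH (3 equiv), EtOH/H2O, reflux; then aq. HCl
Reagents that add atoms: benzyl bromide, BrCc1ccccc1
Why: Williamson etherification of the phenoxide; the carboxylate is a much weaker nucleophile in aqueous ethanol and any benzyl ester formed is saponified by the excess hydroxide, so acidification should give the O-benzyl acid directly.

Step 2
Reactants: 2 3-[4-(benzyloxy)-3-methoxyphenyl]propanoic acid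
Product: 4 ethyl 5-[4-(benzyloxy)-3-methoxyphenyl]-3-oxopentanoate, via acyl imidazolide 3 (not isolated)
Conditions: CDI (1.1 equiv), THF, rt; then KO2CCH2CO2Et (1.5 equiv), MgCl2 (1.5 equiv), Et3N (2 equiv), THF/MeCN, rt to 40 °C; aq. HCl
Reagents that add atoms: potassium ethyl malonate, CCOC(=O)CC(=O)[O-].[K+]
Why: Masamune-type homologation; the acid is activated as its acyl imidazolide, which C-acylates the magnesium enolate of the malonate half-ester, and decarboxylation leaves the β-keto ester without any strong base.

Step 3
Reactants: 4 ethyl 5-[4-(benzyloxy)-3-methoxyphenyl]-3-oxopentanoate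
Product: 5 ethyl (3S)-5-[4-(benzyloxy)-3-methoxyphenyl]-3-hydroxypentanoate
Conditions: H2 (10 bar), RuCl2[(S)-BINAP] (0.5 mol%), EtOH, 60 °C
Reagents that add atoms: none
Why: Noyori asymmetric hydrogenation of a β-keto ester; the chelated substrate is reduced on the face set by the (S)-BINAP ligand, which for an unbranched 3-oxoalkanoate should give the (3S)-alcohol, the future C2 of the ring. Benzyl aryl ethers are inert to this homogeneous ruthenium catalyst.

Step 4
Reactants: 5 ethyl (3S)-5-[4-(benzyloxy)-3-methoxyphenyl]-3-hydroxypentanoate; 6 tert-butyl acetate
Product: 8 tert-butyl (5S)-7-[4-(benzyloxy)-3-methoxyphenyl]-5-hydroxy-3-oxoheptanoate, via lithium enolate of tert-butyl acetate 7 (not isolated)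
Conditions: LiN(i-Pr)2 (LDA, 4.2 equiv), 6 (4.2 equiv), THF, −78 °C; then 5, −78 to −30 °C; aq. NH4Cl
Reagents that add atoms: none
Why: Crossed Claisen condensation; one equivalent of enolate deprotonates the hydroxyl, further enolate acylates at the ethyl ester, and the β-keto ester is protected from over-addition as its own enolate. The carbinol centre is not touched.

Step 5
Reactants: 8 tert-butyl (5S)-7-[4-(benzyloxy)-3-methoxyphenyl]-5-hydroxy-3-oxoheptanoate
Product: 9 tert-butyl (3R,5S)-7-[4-(benzyloxy)-3-methoxyphenyl]-3,5-dihydroxyheptanoate
Conditions: Me4NBH(OAc)3 (6 equiv), MeCN/AcOH (1:1), −30 °C; aq. potassium sodium tartrate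
Reagents that add atoms: none
Why: Evans–Saksena reduction; the C5 hydroxyl exchanges an acetate on boron and delivers hydride intramolecularly through a chair transition state to the acid-activated ketone, which should set C3 anti to C5 (3R).

Step 6
Reactants: 9 tert-butyl (3R,5S)-7-[4-(benzyloxy)-3-methoxyphenyl]-3,5-dihydroxyheptanoate
Product: 11 (4R,6S)-6-{2-[4-(benzyloxy)-3-methoxyphenyl]ethyl}-4-hydroxyoxan-2-one, via dihydroxy acid 10 (not isolated)
Conditions: CF3CO2H/CH2Cl2 (1:5), 0 °C to rt; toluene azeotrope
Reagents that add atoms: none
Why: Acid cleavage of the tert-butyl ester with loss of 2-methylpropene, followed by spontaneous δ-lactonisation of the hydroxy acid. The anti diol gives the cis lactone with both substituents equatorial, and no bond to a stereocentre is broken.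

Step 7
Reactants: 11 (4R,6S)-6-{2-[4-(benzyloxy)-3-methoxyphenyl]ethyl}-4-hydroxyoxan-2-one
Product: 12 (4R,6S)-6-{2-[4-(benzyloxy)-3-methoxyphenyl]ethyl}oxane-2,4-diol (both anomers)
Conditions: i-Bu2AlH (DIBAL-H, 2.3 equiv), CH2Cl2, −78 °C; MeOH, then aq. potassium sodium tartrate
Reagents that add atoms: none
Why: Half-reduction of a δ-lactone to the lactol; the tetrahedral aluminium hemiacetal is stable at −78 °C and is released on work-up, one extra equivalent of hydride being consumed by the free hydroxyl.

Step 8
Reactants: 13 5-bromo-2-hydroxy-3-methoxybenzaldehyde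
Product: 15 5-bromo-3-methoxybenzene-1,2-diol, via aryl formate 14 (not isolated)
Conditions: 30% H2O2 (1.3 equiv), NaOH (1.1 equiv), H2O/THF, 0 °C to rt, N2; then aq. HCl
Reagents that add atoms: hydrogen peroxide, OO
Why: Dakin oxidation; hydroperoxide adds to the aldehyde, the aryl group migrates to oxygen (helped by the ortho phenoxide), and the aryl formate is hydrolysed in the alkaline medium to the catechol.

Step 9
Reactants: 15 5-bromo-3-methoxybenzene-1,2-diol
Product: 16 1,2-bis(benzyloxy)-5-bromo-3-methoxybenzene
Conditions: BnBr (2.3 equiv), K2CO3 (3 equiv), DMF, 60 °C, N2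
Reagents that add atoms: benzyl bromide, BrCc1ccccc1
Why: Double Williamson etherification of the catechol; the aryl bromide is inert under these conditions.

Step 10
Reactants: 12 (4R,6S)-6-{2-[4-(benzyloxy)-3-methoxyphenyl]ethyl}oxane-2,4-diol; 16 1,2-bis(benzyloxy)-5-bromo-3-methoxybenzene
Product: 18 (3R,5S)-1-[3,4-bis(benzyloxy)-5-methoxyphenyl]-7-[4-(benzyloxy)-3-methoxyphenyl]heptane-1,3,5-triol as both C1 epimers, via arylmagnesium bromide 17 (not isolated)
Conditions: 16 (3.6 equiv), Mg turnings, BrCH2CH2Br (cat.), THF, 50 °C; then 12, THF, 0 °C to rt; aq. NH4Cl
Reagents that add atoms: none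
Why: Grignard addition to a lactol, which reacts as its open hydroxy aldehyde; two equivalents of 17 are spent on the two hydroxyls and a third adds to the aldehyde, so the triol appears directly under basic conditions. The new C1 carbinol is formed without control, which is intended because the next step is stereoconvergent.

Step 11
Reactants: 18 (3R,5S)-1-[3,4-bis(benzyloxy)-5-methoxyphenyl]-7-[4-(benzyloxy)-3-methoxyphenyl]heptane-1,3,5-triol (both C1 epimers)
Product: 19 (2S,4R,6S)-2-{2-[4-(benzyloxy)-3-methoxyphenyl]ethyl}-6-[3,4-bis(benzyloxy)-5-methoxyphenyl]oxan-4-ol (all-cis)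
Conditions: p-TsOH·H2O (10 mol%), CH2Cl2 (0.02 M), rt
Reagents that add atoms: none
Why: p-TsOH protonates the benzylic C1 hydroxyl of either epimer of 18 and water leaves, giving a benzylic cation delocalised onto the para benzyloxy oxygen (a quinone-methide-like oxocarbenium ion); the C5 hydroxyl adds to this carbon, which forms O1–C6 and closes the oxane, and loss of a proton returns the acid. The closest known reaction type is the acid-catalysed dehydrative cycloetherification (SN1 cyclodehydration) of 1-aryl-1,5-diols with para-alkoxyaryl groups to cis-2-aryl-6-alkyltetrahydropyrans. The ring closes in a 6-exo-trig mode, oxygen attacking the exocyclic cationic sp2 carbon through a chair in which the arylethyl chain on C2 and the hydroxyl on C4 are equatorial. The new stereocentre C6 is controlled by the existing centres C2 and C4: the aryl group takes the remaining equatorial site, so H6 is axial and cis to H2 and H4 (6S). Because the product is itself a para-alkoxybenzyl ether it can re-ionise, so both C1 epimers and any kinetically formed 2,6-trans ether should drain into the all-equatorial isomer under thermodynamic control. The step needs site selectivity in ionisation, secured because only C1 is benzylic while the C3 and C5 carbinols are unactivated; it needs selectivity between the two hydroxyl nucleophiles, secured because O5 closes a six-membered ring whereas O3 could only give a strained oxetane that would reopen; and it needs E1 proton loss to the styrene to stay reversible, which mild catalytic acid, room temperature and dilution should ensure. Since the para oxygen is flanked by two ortho substituents and donates less than an unhindered one, a moderate rise in temperature is preferred over a stronger acid if conversion is slow.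

Step 12
Reactants: 19 (2S,4R,6S)-2-{2-[4-(benzyloxy)-3-methoxyphenyl]ethyl}-6-[3,4-bis(benzyloxy)-5-methoxyphenyl]oxan-4-ol
Product: 20 (2S,4R,6S)-6-(3,4-dihydroxy-5-methoxyphenyl)-2-[2-(4-hydroxy-3-methoxyphenyl)ethyl]oxan-4-ol (target)
Conditions: H2 (1 atm), 10% Pd/C, EtOAc/EtOH, rt; filtration under Ar
Reagents that add atoms: none
Why: Hydrogenolysis of three aryl benzyl ethers; bonds with a phenoxide-type leaving group should be cleaved much faster in a neutral solvent than the C6–O1 ring bond, a secondary benzylic dialkyl ether. No stereocentre is affected.

## Compound list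

1 | 3-(4-hydroxy-3-methoxyphenyl)propanoic acid (dihydroferulic acid) | COc1cc(CCC(=O)O)ccc1O | starting material
2 | 3-[4-(benzyloxy)-3-methoxyphenyl]propanoic acid | COc1cc(CCC(=O)O)ccc1OCc1ccccc1 | intermediate
3 | 1-{3-[4-(benzyloxy)-3-methoxyphenyl]propanoyl}imidazole (acyl imidazolide) | COc1cc(CCC(=O)n2ccnc2)ccc1OCc1ccccc1 | intermediate
4 | ethyl 5-[4-(benzyloxy)-3-methoxyphenyl]-3-oxopentanoate | COc1cc(CCC(=O)CC(=O)OCC)ccc1OCc1ccccc1 | intermediate
5 | ethyl (3S)-5-[4-(benzyloxy)-3-methoxyphenyl]-3-hydroxypentanoate | COc1cc(CC[C@H](O)CC(=O)OCC)ccc1OCc1ccccc1 | intermediate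
6 | tert-butyl acetate | CC(=O)OC(C)(C)C | starting material
7 | lithium 1-(tert-butoxy)ethen-1-olate (lithium enolate of tert-butyl acetate) | [Li+].[O-]C(=C)OC(C)(C)C | intermediate
8 | tert-butyl (5S)-7-[4-(benzyloxy)-3-methoxyphenyl]-5-hydroxy-3-oxoheptanoate | COc1cc(CC[C@H](O)CC(=O)CC(=O)OC(C)(C)C)ccc1OCc1ccccc1 | intermediate
9 | tert-butyl (3R,5S)-7-[4-(benzyloxy)-3-methoxyphenyl]-3,5-dihydroxyheptanoate | COc1cc(CC[C@H](O)C[C@@H](O)CC(=O)OC(C)(C)C)ccc1OCc1ccccc1 | intermediate
10 | (3R,5S)-7-[4-(benzyloxy)-3-methoxyphenyl]-3,5-dihydroxyheptanoic acid | COc1cc(CC[C@H](O)C[C@@H](O)CC(=O)O)ccc1OCc1ccccc1 | intermediate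
11 | (4R,6S)-6-{2-[4-(benzyloxy)-3-methoxyphenyl]ethyl}-4-hydroxyoxan-2-one | COc1cc(CC[C@H]2C[C@@H](O)CC(=O)O2)ccc1OCc1ccccc1 | intermediate
12 | (4R,6S)-6-{2-[4-(benzyloxy)-3-methoxyphenyl]ethyl}oxane-2,4-diol (both anomers) | COc1cc(CC[C@H]2C[C@@H](O)CC(O)O2)ccc1OCc1ccccc1 | intermediate
13 | 5-bromo-2-hydroxy-3-methoxybenzaldehyde | COc1cc(Br)cc(C=O)c1O | starting material
14 | 5-bromo-2-hydroxy-3-methoxyphenyl formate | COc1cc(Br)cc(OC=O)c1O | intermediate
15 | 5-bromo-3-methoxybenzene-1,2-diol | COc1cc(Br)cc(O)c1O | intermediate
16 | 1,2-bis(benzyloxy)-5-bromo-3-methoxybenzene | COc1cc(Br)cc(OCc2ccccc2)c1OCc1ccccc1 | intermediate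
17 | [3,4-bis(benzyloxy)-5-methoxyphenyl]magnesium bromide | COc1cc([Mg]Br)cc(OCc2ccccc2)c1OCc1ccccc1 | intermediate
18 | (3R,5S)-1-[3,4-bis(benzyloxy)-5-methoxyphenyl]-7-[4-(benzyloxy)-3-methoxyphenyl]heptane-1,3,5-triol (both C1 epimers) | COc1cc(CC[C@H](O)C[C@@H](O)CC(O)c2cc(OCc3ccccc3)c(OCc3ccccc3)c(OC)c2)ccc1OCc1ccccc1 | intermediate
19 | (2S,4R,6S)-2-{2-[4-(benzyloxy)-3-methoxyphenyl]ethyl}-6-[3,4-bis(benzyloxy)-5-methoxyphenyl]oxan-4-ol | COc1cc(CC[C@H]2C[C@@H](O)C[C@@H](c3cc(OCc4ccccc4)c(OCc4ccccc4)c(OC)c3)O2)ccc1OCc1ccccc1 | intermediate
20 | (2S,4R,6S)-6-(3,4-dihydroxy-5-methoxyphenyl)-2-[2-(4-hydroxy-3-methoxyphenyl)ethyl]oxan-4-ol | COc1cc(CC[C@H]2C[C@@H](O)C[C@@H](c3cc(O)c(O)c(OC)c3)O2)ccc1O | target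

## Step count and least certain steps

Total step count: 12 (steps 1–7 on the main chain, steps 8–9 on the aryl fragment, steps 10–12 after the union). Longest linear sequence: 10 steps (1, 2, 3, 4, 5, 6, 7, 10, 11, 12).

**Step 11 (key step).** The most likely failure is sluggish ionisation, because the para benzyloxy group is twisted out of conjugation by its two ortho neighbours. If the reaction is then forced, E1 loss of a proton towards the styrene would make the C3 hydroxyl allylic and ionisable, with erosion of the C4 centre or dehydration, and intermolecular etherification could compete.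
Fallback: setting out from 18, chemoselective oxidation of the benzylic carbinol with MnO2 in CH2Cl2 should give the aryl ketone (3R,5S)-1-[3,4-bis(benzyloxy)-5-methoxyphenyl]-7-[4-(benzyloxy)-3-methoxyphenyl]-3,5-dihydroxyheptan-1-one F1, which equilibrates with its cyclic hemiketal. Reductive etherification with Et3SiH and TMSOTf in CH2Cl2/MeCN at −78 to −40 °C would then reduce the 2-aryl oxocarbenium ion by axial hydride delivery, placing the aryl group equatorial, and the route is rejoined at 19.

**Step 10.** The risks are incomplete opening of the magnesium lactolate, enolisation of the liberated β-alkoxy aldehyde followed by β-elimination, or retro-aldol cleavage. Two equivalents of the aryl nucleophile are also consumed as base.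
Fallback: setting out from 9, ketalisation with 2,2-dimethoxypropane and PPTS should give the anti acetonide tert-butyl 2-[(4R,6S)-6-{2-[4-(benzyloxy)-3-methoxyphenyl]ethyl}-2,2-dimethyl-1,3-dioxan-4-yl]acetate F2. Reduction with i-Bu2AlH in toluene at −78 °C would give the aldehyde 2-[(4R,6S)-6-{2-[4-(benzyloxy)-3-methoxyphenyl]ethyl}-2,2-dimethyl-1,3-dioxan-4-yl]acetaldehyde F3. Addition of the aryllithium made from 16 with n-BuLi in THF at −78 °C would give the carbinol 1-[3,4-bis(benzyloxy)-5-methoxyphenyl]-2-[(4S,6S)-6-{2-[4-(benzyloxy)-3-methoxyphenyl]ethyl}-2,2-dimethyl-1,3-dioxan-4-yl]ethan-1-ol F4 as both epimers. Mild hydrolysis of the acetonide with AcOH/THF/H2O rejoins the route at 18; any ring closure that already begins during this unmasking leads towards 19 and does no harm.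

**Step 6.** The risks are Friedel–Crafts tert-butylation of the electron-rich guaiacyl ring by the tert-butyl cation, acid-induced dehydration of the β-hydroxy lactone, and slow loss of the benzyl ether on long exposure.
Fallback: setting out from 9, the ester would be saponified with NaOH in THF/MeOH/H2O at 40 °C with no cation involved. Careful acidification would give acid 10, now isolated, and lactonisation by azeotropic heating in toluene or with a carbodiimide rejoins the route at 11. No new compound is made.

**Step 12.** The risks are hydrogenolysis of the benzylic C6–O1 ring bond once the phenols are free, and air oxidation of the catechol during isolation.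
Fallback: the order of events is reversed. Setting out from 18, hydrogenolysis (H2, Pd/C, EtOAc) at the triol stage, where the only other benzylic C–O bond is a free alcohol and a poorer leaving group on palladium than an ether, should give (3R,5S)-1-(3,4-dihydroxy-5-methoxyphenyl)-7-(4-hydroxy-3-methoxyphenyl)heptane-1,3,5-triol F5 as both C1 epimers. Cyclodehydration of F5 with catalytic p-TsOH in MeCN under argon, where the free para hydroxyl makes the quinone-methide pathway easier, would rejoin the route at 20.

## Further compounds

F1 | step 11 | (3R,5S)-1-[3,4-bis(benzyloxy)-5-methoxyphenyl]-7-[4-(benzyloxy)-3-methoxyphenyl]-3,5-dihydroxyheptan-1-one | COc1cc(CC[C@H](O)C[C@@H](O)CC(=O)c2cc(OCc3ccccc3)c(OCc3ccccc3)c(OC)c2)ccc1OCc1ccccc1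
F2 | step 10 | tert-butyl 2-[(4R,6S)-6-{2-[4-(benzyloxy)-3-methoxyphenyl]ethyl}-2,2-dimethyl-1,3-dioxan-4-yl]acetate | COc1cc(CC[C@H]2C[C@H](CC(=O)OC(C)(C)C)OC(C)(C)O2)ccc1OCc1ccccc1
F3 | step 10 | 2-[(4R,6S)-6-{2-[4-(benzyloxy)-3-methoxyphenyl]ethyl}-2,2-dimethyl-1,3-dioxan-4-yl]acetaldehyde | COc1cc(CC[C@H]2C[C@H](CC=O)OC(C)(C)O2)ccc1OCc1ccccc1
F4 | step 10 | 1-[3,4-bis(benzyloxy)-5-methoxyphenyl]-2-[(4S,6S)-6-{2-[4-(benzyloxy)-3-methoxyphenyl]ethyl}-2,2-dimethyl-1,3-dioxan-4-yl]ethan-1-ol (both carbinol epimers) | COc1cc(CC[C@H]2C[C@H](CC(O)c3cc(OCc4ccccc4)c(OCc4ccccc4)c(OC)c3)OC(C)(C)O2)ccc1OCc1ccccc1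
F0 | step 6 | none | none
F5 | step 12 | (3R,5S)-1-(3,4-dihydroxy-5-methoxyphenyl)-7-(4-hydroxy-3-methoxyphenyl)heptane-1,3,5-triol (both C1 epimers) | COc1cc(CC[C@H](O)C[C@@H](O)CC(O)c2cc(O)c(O)c(OC)c2)ccc1O
A1 | alternative 1 | 1-[3,4-bis(benzyloxy)-5-methoxyphenyl]-2-{2-[(2S)-4-[4-(benzyloxy)-3-methoxyphenyl]-2-[(tert-butyldimethylsilyl)oxy]butyl]-1,3-dithian-2-yl}ethan-1-ol (both carbinol epimers) | COc1cc(CC[C@H](O[Si](C)(C)C(C)(C)C)CC2(SCCCS2)CC(O)c2cc(OCc3ccccc3)c(OCc3ccccc3)c(OC)c2)ccc1OCc1ccccc1
A2 | alternative 1 | (2S)-2-{2-[4-(benzyloxy)-3-methoxyphenyl]ethyl}oxirane | COc1cc(CC[C@H]2CO2)ccc1OCc1ccccc1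
A3 | alternative 1 | 2-[3,4-bis(benzyloxy)-5-methoxyphenyl]oxirane (racemic) | COc1cc(C2CO2)cc(OCc2ccccc2)c1OCc1ccccc1
A4 | alternative 1 | tert-butyl(1,3-dithian-2-yl)dimethylsilane | CC(C)(C)[Si](C)(C)C1SCCCS1
A5 | alternative 2 | (2S,6S)-2-{2-[4-(benzyloxy)-3-methoxyphenyl]ethyl}-6-[3,4-bis(benzyloxy)-5-methoxyphenyl]oxan-4-one (cis) | COc1cc(CC[C@H]2CC(=O)C[C@@H](c3cc(OCc4ccccc4)c(OCc4ccccc4)c(OC)c3)O2)ccc1OCc1ccccc1
A6 | alternative 2 | (2S,6S)-2-[3,4-bis(benzyloxy)-5-methoxyphenyl]-6-{2-[4-(benzyloxy)-3-methoxyphenyl]ethyl}-4-methylidene-1,3-dioxane (cis) | COc1cc(CC[C@H]2CC(=C)O[C@@H](c3cc(OCc4ccccc4)c(OCc4ccccc4)c(OC)c3)O2)ccc1OCc1ccccc1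
A7 | alternative 2 | 3,4-bis(benzyloxy)-5-methoxybenzaldehyde | COc1cc(C=O)cc(OCc2ccccc2)c1OCc1ccccc1
A8 | alternative 2 | (2S,6S)-2-[3,4-bis(benzyloxy)-5-methoxyphenyl]-6-{2-[4-(benzyloxy)-3-methoxyphenyl]ethyl}-1,3-dioxan-4-one (cis) | COc1cc(CC[C@H]2CC(=O)O[C@@H](c3cc(OCc4ccccc4)c(OCc4ccccc4)c(OC)c3)O2)ccc1OCc1ccccc1
A9 | alternative 3 | (2R,4R,6S)-2-{(E)-2-[4-(benzyloxy)-3-methoxyphenyl]ethenyl}-6-[3,4-bis(benzyloxy)-5-methoxyphenyl]-4-[(tert-butyldimethylsilyl)oxy]oxane (all-cis) | COc1cc(/C=C/[C@H]2C[C@@H](O[Si](C)(C)C(C)(C)C)C[C@@H](c3cc(OCc4ccccc4)c(OCc4ccccc4)c(OC)c3)O2)ccc1OCc1ccccc1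
A10 | alternative 3 | (1S,3R,5E)-1-[3,4-bis(benzyloxy)-5-methoxyphenyl]-7-[4-(benzyloxy)-3-methoxyphenyl]-3-[(tert-butyldimethylsilyl)oxy]hept-5-ene-1,7-diol (both C7 epimers) | COc1cc(C(O)/C=C/C[C@@H](O[Si](C)(C)C(C)(C)C)C[C@H](O)c2cc(OCc3ccccc3)c(OCc3ccccc3)c(OC)c2)ccc1OCc1ccccc1
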